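**Plan**

- Retrosynthesis: the side-chain carbinol C–O bond is cut first (hydration of an isopropenyl group). The dihydrofuran is then cut at O1–C2 and C3a–C3 (benzofuran numbering O1, C2, C3, C3a, C4–C7, C7a), which gives deoxyhumulone and a C5 1,4-bis-allylic electrophile. Finally the two ring–prenyl bonds and the ring–acyl bond are cut back to phloroglucinol.
- Enabling feature: the prenylated carbon C3a and the oxygen on the neighbouring C7a are adjacent C- and O-nucleophilic sites of a symmetric diprenyl acylphloroglucinol ring. C2, C3 and the three side-chain carbons on C2 form one isoprenoid five-carbon piece that can bridge these two sites.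
- Forward: the carbocycle is bought as phloroglucinol, acylated and twice C-prenylated. The C5 bis-electrophile is made from prenol in three steps. The dihydrofuran, the only ring formed, closes in one flask by dearomatising C-allylation followed by O-allylation, and hydration of the isopropenyl group ends the route.
- Stereochemistry: C3a (S) comes from a chiral Pd–ligand complex that distinguishes the enantiotopic faces of the prenylated ring carbons. C2 (S, trans to the C3a prenyl group) comes from ligand- and substrate-controlled, reversible O-attack on an equilibrating π-allyl. The last step creates no stereocentre.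

Key step: step 6

Remark on tautomers: all β-triketone compounds are written in the enol form of the target SMILES; other tautomers are the same compound.

Remark on the ligand: the sense of induction for a prochiral nucleophile cannot be read from the usual ligand model, so the first run assigns it, and the ligand enantiomer is chosen to deliver the (3aS) series.

Remark on the bis-electrophile: the carbonate must sit on the CH2 next to CH= and the acetate on the CH2 next to C(CH3)=, since the reverse placement would lead to a 2-methyl-2-vinyl dihydrofuran. Pd-catalysed 1,4-opening of 2-methyl-2-vinyloxirane by acetate gives that reverse placement, so prenol is the C5 source.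

**Step 1**
Reactants: 1 phloroglucinol; 2 3-methylbutanoyl chloride
Product: 3 1-(2,4,6-trihydroxyphenyl)-3-methylbutan-1-one (phlorisovalerophenone)
Conditions: AlCl3 (3 equiv), PhNO2/CH2Cl2, 0 °C to rt; 1 M HCl
Reagents that add atoms: none
Why: Friedel–Crafts acylation of the highly activated, threefold-symmetric arene should stop after one acyl group because the aryl ketone deactivates the ring and binds the Lewis acid; no stereocentre is formed.

**Step 2**
Reactants: 3 1-(2,4,6-trihydroxyphenyl)-3-methylbutan-1-one; 4 1-bromo-3-methylbut-2-ene (prenyl bromide, 2 equiv)
Product: 5 deoxyhumulone, 1-[2,4,6-trihydroxy-3,5-bis(3-methylbut-2-en-1-yl)phenyl]-3-methylbutan-1-one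
Conditions: 10% aq. KOH, 0 °C, argon; then dilute HCl
Reagents that add atoms: none
Why: twofold C-alkylation of the ambident phloroglucinolate by an allylic bromide in water, where solvation of the oxygens favours C- over O-prenylation and the two free ring carbons are the open sites, is the classical entry to this compound in moderate yield; no stereocentre is formed.

**Step 3**
Reactants: 6 3-methylbut-2-en-1-ol (prenol); 7 methyl chloroformate
Product: 8 methyl 3-methylbut-2-en-1-yl carbonate
Conditions: pyridine, CH2Cl2, 0 °C
Reagents that add atoms: none
Why: O-acylation of a primary allylic alcohol by a chloroformate (carbonate formation) is routine and leaves the trisubstituted alkene untouched.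

**Step 4**
Reactants: 8 methyl 3-methylbut-2-en-1-yl carbonate
Product: 9 (2E)-4-hydroxy-3-methylbut-2-en-1-yl methyl carbonate
Conditions: SeO2 (0.3 equiv), t-BuOOH (2.5 equiv), salicylic acid (0.1 equiv), CH2Cl2, 0 °C to rt, stopped before the enal builds up
Reagents that add atoms: tert-butyl hydroperoxide, CC(C)(C)OO (terminal oxidant); selenium dioxide, O=[Se]=O (catalytic oxygen carrier)
Why: Riley allylic oxidation with catalytic SeO2 attacks a trisubstituted alkene at the methyl group on the E side through an ene/[2,3]-sigmatropic sequence, so the E geometry follows from the mechanism and the deactivated CH2O carbon is spared, as is usual for prenyl esters.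

**Step 5**
Reactants: 9 (2E)-4-hydroxy-3-methylbut-2-en-1-yl methyl carbonate; 10 acetic anhydride
Product: 11 (2E)-4-(methoxycarbonyloxy)-2-methylbut-2-en-1-yl acetate
Conditions: pyridine, DMAP (cat.), CH2Cl2, 0 °C to rt
Reagents that add atoms: none
Why: DMAP-catalysed acetylation of a primary allylic alcohol should be clean and touches neither the carbonate nor the alkene geometry.

**Step 6**
Reactants: 5 deoxyhumulone; 11 (2E)-4-(methoxycarbonyloxy)-2-methylbut-2-en-1-yl acetate (1.05 equiv)
Product: 13 (2S,3aS)-6-hydroxy-5-(3-methylbutanoyl)-3a,7-bis(3-methylbut-2-en-1-yl)-2-(prop-1-en-2-yl)-2,3-dihydro-1-benzofuran-4(3aH)-one, via C-allylated dienone acetate 12 (not isolated)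
Conditions: Pd2(dba)3·CHCl3 (2.5 mol%), DACH-phenyl Trost ligand (7.5 mol%, enantiomer chosen for the configuration of 13), Cs2CO3 (1.1 equiv), degassed THF, 0 °C then 40 °C
Reagents that add atoms: none
Why: Proposed new method: Pd(0) ionises the methyl carbonate end of 11 first (decarboxylative and irreversible, far faster than the acetate end), the caesium phloroglucinolate of 5 attacks the unsubstituted CH2 terminus of this π-allyl through a prenyl-bearing ring carbon to give the dearomatised dienone 12 with the C3a quaternary centre, and ionisation of the allylic acetate of 12 then gives a second π-allyl that is captured at its internal CH terminus by the enolic oxygen on the neighbouring carbon (future C7a). The closest known reaction types are the Pd-catalysed tandem C-/O-allylation of cyclic 1,3-diones with but-2-ene-1,4-diyl diesters to 2-vinyl-2,3-dihydrofurans, the Pd-catalysed dearomative C-allylation of diprenylated acylphloroglucinols and the Trost-ligand-controlled allylic dearomatisation of phenols; their merger into one enantioselective annulation is what is new. The dihydrofuran closes in the 5-exo mode (O1–C2 bond, isopropenyl group left outside the ring), which is favoured over 7-endo attack at the CH2 terminus. C3a is controlled by the chiral ligand, which must choose between the enantiotopic faces of the two prenylated carbons of the symmetric nucleophile (both give the same constitution), and C2 is controlled by the ligand together with the C3a centre in the anti attack of oxygen on π-allyl diastereomers that interconvert by a π–σ–π shift through their CH2 terminus. Because 13 is an allylic vinylogous ester that Pd(0) can reopen, the ring closure is reversible and should funnel to the less crowded trans isomer with the isopropenyl group anti to the C3a prenyl group and to the isomer that keeps the acyl β-dicarbonyl chelate intact. The selectivities needed are carbonate-before-acetate ionisation (secured by the two different leaving groups), C- rather than O-allylation at a prenylated and not the acylated carbon (the known preference of these phloroglucinolates, whose aryl allyl ethers re-ionise), and closure through the C7a oxygen instead of the C4 oxygen, which is tied up in the hydrogen-bonded or caesium-chelated acyl unit.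

**Step 7**
Reactants: 13 (2S,3aS)-6-hydroxy-5-(3-methylbutanoyl)-3a,7-bis(3-methylbut-2-en-1-yl)-2-(prop-1-en-2-yl)-2,3-dihydro-1-benzofuran-4(3aH)-one
Product: 15 (2S,3aS)-6-hydroxy-2-(2-hydroxypropan-2-yl)-5-(3-methylbutanoyl)-3a,7-bis(3-methylbut-2-en-1-yl)-2,3-dihydro-1-benzofuran-4(3aH)-one, via tertiary hydroperoxide 14 (not isolated)
Conditions: Co(acac)2 (20 mol%), PhSiH3 (2 equiv), O2 (1 atm), THF/i-PrOH, 0 °C to rt; then PPh3
Reagents that add atoms: dioxygen, O=O
Why: in the Mukaiyama hydration a cobalt hydride transfers a hydrogen atom to the accessible CH2 terminus of the 1,1-disubstituted alkene much faster than to the trisubstituted prenyl alkenes or the tetrasubstituted enol ether, the tertiary radical is trapped by O2 and the peroxide is reduced to the carbinol; the new carbinol carbon bears two methyl groups and is not stereogenic, and C2 and C3a are not touched.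

**Compound list**

1 | phloroglucinol (benzene-1,3,5-triol) | Oc1cc(O)cc(O)c1 | starting material
2 | 3-methylbutanoyl chloride | CC(C)CC(Cl)=O | starting material
3 | 1-(2,4,6-trihydroxyphenyl)-3-methylbutan-1-one | CC(C)CC(=O)c1c(O)cc(O)cc1O | intermediate
4 | 1-bromo-3-methylbut-2-ene (prenyl bromide) | CC(C)=CCBr | starting material
5 | deoxyhumulone, 1-[2,4,6-trihydroxy-3,5-bis(3-methylbut-2-en-1-yl)phenyl]-3-methylbutan-1-one | CC(C)=CCc1c(O)c(CC=C(C)C)c(O)c(C(=O)CC(C)C)c1O | intermediate
6 | 3-methylbut-2-en-1-ol (prenol) | CC(C)=CCO | starting material
7 | methyl chloroformate | COC(Cl)=O | starting material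
8 | methyl 3-methylbut-2-en-1-yl carbonate | CC(C)=CCOC(=O)OC | intermediate
9 | (2E)-4-hydroxy-3-methylbut-2-en-1-yl methyl carbonate | OC/C(C)=C/COC(=O)OC | intermediate
10 | acetic anhydride | CC(=O)OC(C)=O | starting material
11 | (2E)-4-(methoxycarbonyloxy)-2-methylbut-2-en-1-yl acetate | CC(=O)OC/C(C)=C/COC(=O)OC | intermediate
12 | (6S)-6-[(2E)-4-acetoxy-3-methylbut-2-en-1-yl]-3,5-dihydroxy-2-(3-methylbutanoyl)-4,6-bis(3-methylbut-2-en-1-yl)cyclohexa-2,4-dien-1-one (forms in the flask in step 6) | CC(C)=CCC1=C(O)[C@@](C/C=C(\C)COC(C)=O)(CC=C(C)C)C(=O)C(C(=O)CC(C)C)=C1O | intermediate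
13 | (2S,3aS)-6-hydroxy-5-(3-methylbutanoyl)-3a,7-bis(3-methylbut-2-en-1-yl)-2-(prop-1-en-2-yl)-2,3-dihydro-1-benzofuran-4(3aH)-one | CC(C)=CCC1=C2O[C@H](C(C)=C)C[C@]2(CC=C(C)C)C(=O)C(C(=O)CC(C)C)=C1O | intermediate
14 | (2S,3aS)-2-(2-hydroperoxypropan-2-yl)-6-hydroxy-5-(3-methylbutanoyl)-3a,7-bis(3-methylbut-2-en-1-yl)-2,3-dihydro-1-benzofuran-4(3aH)-one (forms in the flask in step 7) | CC(C)=CCC1=C2O[C@H](C(C)(C)OO)C[C@]2(CC=C(C)C)C(=O)C(C(=O)CC(C)C)=C1O | intermediate
15 | (2S,3aS)-6-hydroxy-2-(2-hydroxypropan-2-yl)-5-(3-methylbutanoyl)-3a,7-bis(3-methylbut-2-en-1-yl)-2,3-dihydro-1-benzofuran-4(3aH)-one | CC(C)=CCC1=C2O[C@H](C(C)(C)O)C[C@]2(CC=C(C)C)C(=O)C(C(=O)CC(C)C)=C1O | target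

Total step count: 7.
Longest linear sequence: 5 steps (steps 3, 4, 5, 6, 7, from prenol); the phloroglucinol branch has 4 (steps 1, 2, 6, 7).

**Steps most likely to fail**

1. Step 6 (proposed new method).
   - What may go wrong: poor discrimination of the enantiotopic faces of the prenylated ring carbons, O-allylation that does not revert to C-allylation, closure through the acyl-side oxygen, weak diastereocontrol at C2, or loss of the second π-allyl by β-hydride elimination to a diene.
   - Fallback with known chemistry, setting out from 5 and returning at 15: C-prenylation of 5 with 4 (NaOMe, MeOH, 0 °C) gives lupulone F1. Shi epoxidation (D-fructose-derived ketone, Oxone, buffered K2CO3, MeCN/dimethoxymethane–water, 0 °C), held at partial conversion, should place an (R)-epoxide on one of the two geminal prenyl groups to give the (6S,2′R)-epoxylupulone F2 beside its C6 epimer. Brief K2CO3/MeOH then opens the epoxide 5-exo at its secondary carbon by the neighbouring enol oxygen with inversion, giving 15 directly together with its 3a-epimer, which is removed by chromatography. C2 is then reagent-controlled, C3a is secured by separation, and step 7 is not needed.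

2. Step 7.
   - What may go wrong: hydrogen-atom transfer also to the prenyl alkenes, oxidative degradation of the electron-rich enol under O2 and cobalt, or sequestration of the catalyst by the β-triketone.
   - Fallback setting out from 13 and returning at 15: oxymercuration–demercuration, an ionic and oxygen-free path. Hg(OAc)2 (1.0 equiv) in THF/water at 0 °C should give the β-hydroxyalkylmercury acetate F3 (both epimers at the transient carbinol carbon, which loses its stereogenicity in the next operation). NaBH4 in aqueous NaOH at 0 °C replaces mercury by hydrogen and gives 15. The 1,1-disubstituted alkene forms its mercurinium ion faster than the prenyl groups, and one equivalent of the mercury salt limits mercury-induced chroman formation from the C7 prenyl group and the C6 hydroxyl.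

3. Step 2.
   - What may go wrong: under- and over-prenylation, O-prenylation and geminal diprenylation give a mixture that is hard to separate.
   - Fallback setting out from 3 and returning at 5: Lewis-acid Friedel–Crafts prenylation with 2-methylbut-3-en-2-ol (2 equiv) and BF3·OEt2 in dioxane at rt. This goes through the neutral phenol and a prenyl cation equivalent instead of the phenolate, so irreversible O-alkylation and geminal dialkylation are avoided; acid-induced chroman formation is its own limit and is held down by a short reaction time. No compound outside the list arises on this detour (entry F0).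

**Further compounds**

F1 | step 6 | lupulone, 3,5-dihydroxy-2-(3-methylbutanoyl)-4,6,6-tris(3-methylbut-2-en-1-yl)cyclohexa-2,4-dien-1-one | CC(C)=CCC1=C(O)C(CC=C(C)C)(CC=C(C)C)C(=O)C(C(=O)CC(C)C)=C1O
F2 | step 6 | (6S)-6-{[(2R)-3,3-dimethyloxiran-2-yl]methyl}-3,5-dihydroxy-2-(3-methylbutanoyl)-4,6-bis(3-methylbut-2-en-1-yl)cyclohexa-2,4-dien-1-one | CC(C)=CCC1=C(O)[C@@](C[C@H]2OC2(C)C)(CC=C(C)C)C(=O)C(C(=O)CC(C)C)=C1O
F3 | step 7 | acetoxy{2-hydroxy-2-[(2S,3aS)-6-hydroxy-5-(3-methylbutanoyl)-3a,7-bis(3-methylbut-2-en-1-yl)-4-oxo-2,3,3a,4-tetrahydro-1-benzofuran-2-yl]propyl}mercury, both epimers at the carbinol carbon | CC(C)=CCC1=C2O[C@H](C(C)(O)C[Hg]OC(C)=O)C[C@]2(CC=C(C)C)C(=O)C(C(=O)CC(C)C)=C1O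
F0 | step 2 | none | none
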